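**Retrosynthetic overview**

1. Target 31 ⇐ cycloadduct 29 (ether cleavage, C–B oxidation) ⇐ intramolecular Diels–Alder reaction of the eleven-membered triene 28, which closes the cyclohexene (C2–C3 bond) and the cyclopentane (C16–C4 bond) in one operation and sets C2, C3, C4 and C16.
2. Enabling feature: the cyclohexene ring with the tetrasubstituted C1=C15 alkene is a Diels–Alder retron. Its diene carbons C1, C15 and C16 already lie in the eleven-membered ring, and the cyclopentane carbons C5–C6–C7 are a three-carbon tether from C7 (next to C16) to the dienophile carbon C4. With the tether on the Z (inside) terminus of the diene only the cis ring fusion can form.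
3. Macrocycle 28 ⇐ open-chain ynal 25 by nickel-catalysed reductive alkyne–aldehyde cyclisation (C8–C9 bond, exocyclic methylene, C9 carbinol).
4. 25 ⇐ palladium coupling of (Z)-iodoalkene 12 with the alkenylzirconium from ynol ether 21; 12 from a rhodium-catalysed conjugate alkynylation (C7) and a Negishi coupling (boronate dienophile), 21 from (R)-citronellyl bromide (C12).
5. Ring order: eleven-membered ring (step 15), then cyclohexene and cyclopentane together (step 17); no ring is closed afterwards.

Key step: step 17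

Remarks (valid for the whole text):
- Carbon numbering: C1=C15 is the ring alkene (C15 carries the vinylic methyl), C2 (allylic) and C3 are the carbinol carbons, C4 is the quaternary carbon, C5–C6 the cyclopentane CH2 groups, C7 the cyclopentane CH next to the methylene-bearing C8, C9 the acetoxy carbon, C10–C11 CH2, C12 the methyl-bearing CH, C13–C14 CH2 back to C1, C16 the ring-fusion CH.
- Abbreviations: PMB = 4-methoxybenzyl, TBS = tert-butyldimethylsilyl, TIPS = triisopropylsilyl, Bpin = 4,4,5,5-tetramethyl-1,3,2-dioxaborolan-2-yl.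
- Assumption: the sense of induction of the ligand in step 1 is assigned by analogy with simple β-substituted enals; the ligand antipode is used if the opposite enantiomer of 3 forms.

**Route**

Step 1
Reactants: 1 (E)-4,4-dimethoxybut-2-enal; 2 ethynyltri(propan-2-yl)silane
Product: 3 (S)-4,4-dimethoxy-3-[(triisopropylsilyl)ethynyl]butanal
Conditions: [Rh(OAc)(C2H4)2]2 (2.5 mol%), (R)-DTBM-SEGPHOS (6 mol%), MeOH, 40 °C
Reagents that add atoms: none
Why: Rhodium-catalysed asymmetric conjugate alkynylation of an enal with a bulky silylacetylene, a known reaction of β-substituted enals; the bisphosphine-bound alkynylrhodium adds to one enantioface of the acceptor and sets C7.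

Step 2
Reactants: 3 (S)-4,4-dimethoxy-3-[(triisopropylsilyl)ethynyl]butanal
Product: 4 (S)-4,4-dimethoxy-3-[(triisopropylsilyl)ethynyl]butan-1-ol
Conditions: NaBH4, MeOH, 0 °C
Reagents that add atoms: none
Why: Borohydride reduction of the aldehyde leaves acetal, silylalkyne and the stereocentre untouched.

Step 3
Reactants: 4 (S)-4,4-dimethoxy-3-[(triisopropylsilyl)ethynyl]butan-1-ol
Product: 5 (S)-[3-(dimethoxymethyl)-5-iodopent-1-yn-1-yl]tri(propan-2-yl)silane
Conditions: I2, PPh3, imidazole, CH2Cl2, 0 °C
Reagents that add atoms: iodine (II)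
Why: Appel-type iodination of the primary alcohol by SN2 displacement of the oxyphosphonium group, with imidazole buffering the acetal.

Step 4
Reactants: 6 propyne
Product: 8 2-[(Z)-2-bromoprop-1-en-1-yl]-4,4,5,5-tetramethyl-1,3,2-dioxaborolane, via dibromo[(Z)-2-bromoprop-1-en-1-yl]borane 7 (not isolated)
Conditions: BBr3, CH2Cl2, −78 °C; then pinacol, −78 → 23 °C
Reagents that add atoms: boron tribromide (BrB(Br)Br); pinacol (CC(C)(O)C(C)(C)O)
Why: syn-Bromoboration of the terminal alkyne puts bromine on the internal carbon and boron on the terminal carbon, cis to each other, and ligand exchange with pinacol gives the configurationally stable (Z)-bromoalkenylboronate.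

Step 5
Reactants: 5 (S)-[3-(dimethoxymethyl)-5-iodopent-1-yn-1-yl]tri(propan-2-yl)silane; 8 2-[(Z)-2-bromoprop-1-en-1-yl]-4,4,5,5-tetramethyl-1,3,2-dioxaborolane
Product: 10 2-[(1Z,5S)-5-(dimethoxymethyl)-2-methyl-7-(triisopropylsilyl)hept-1-en-6-yn-1-yl]-4,4,5,5-tetramethyl-1,3,2-dioxaborolane, via alkylzinc iodide 9 (not isolated)
Conditions: Zn, LiCl, THF, 40 °C; then 8, Pd(P(t-Bu)3)2 (2 mol%), THF, 23 °C
Reagents that add atoms: none
Why: Zinc insertion into the primary C–I bond followed by Negishi coupling at the C–Br bond of 8 with retention; without base the pinacol boronate does not transmetalate, so the chain carbon C5 ends cis to boron across C4=C3.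

Step 6
Reactants: 10 2-[(1Z,5S)-5-(dimethoxymethyl)-2-methyl-7-(triisopropylsilyl)hept-1-en-6-yn-1-yl]-4,4,5,5-tetramethyl-1,3,2-dioxaborolane
Product: 11 (2S,5Z)-5-methyl-6-(Bpin)-2-[(triisopropylsilyl)ethynyl]hex-5-enal
Conditions: CF3CO2H/H2O (9:1), CH2Cl2, 0 °C; crude product used at once
Reagents that add atoms: water (O)
Why: Acid hydrolysis of the dimethyl acetal, run cold and without storage of the α-alkynyl aldehyde so that C7 does not epimerise or isomerise to the allene.

Step 7
Reactants: 11 (2S,5Z)-5-methyl-6-(Bpin)-2-[(triisopropylsilyl)ethynyl]hex-5-enal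
Product: 12 2-[(1Z,5R,6Z)-7-iodo-2-methyl-5-[(triisopropylsilyl)ethynyl]octa-1,6-dien-1-yl]-4,4,5,5-tetramethyl-1,3,2-dioxaborolane
Conditions: EtPPh3I, n-BuLi, THF, 23 °C; I2, −78 °C; NaN(SiMe3)2, −20 °C; then 11, −78 °C
Reagents that add atoms: ethyltriphenylphosphonium iodide (CC[P+](c1ccccc1)(c1ccccc1)c1ccccc1.[I-]); iodine (II)
Why: Stork–Zhao iodo-olefination, in which the α-iodo ylide reacts under kinetic control at low temperature to give the (Z)-2-iodoalkene (iodine cis to C7), the geometry that later places the tether on the inside of the diene.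

Step 8
Reactants: 13 (4-methoxyphenyl)methanol; 14 trichloroethene
Product: 15 1-{[(E)-1,2-dichloroethenyl]oxymethyl}-4-methoxybenzene
Conditions: KH, THF, 0 → 23 °C
Reagents that add atoms: none
Why: The potassium alkoxide adds anti to dichloroacetylene formed in situ from trichloroethene, a known synthesis of (E)-1,2-dichlorovinyl ethers, which are stable precursors of alkoxyacetylides.

Step 9
Reactants: 16 (R)-citronellyl bromide
Product: 18 (R)-6-bromo-4-methylhexan-1-ol, via (R)-6-bromo-4-methylhexanal 17 (not isolated)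
Conditions: O3, CH2Cl2/MeOH, −78 °C; then NaBH4, −78 → 0 °C
Reagents that add atoms: ozone ([O-][O+]=O)
Why: Ozonolysis of the trisubstituted alkene with reductive work-up gives the primary alcohol and leaves the alkyl bromide and C12 unchanged.

Step 10
Reactants: 18 (R)-6-bromo-4-methylhexan-1-ol
Product: 19 (R)-[(6-bromo-4-methylhexyl)oxy](tert-butyl)dimethylsilane
Conditions: TBSCl, imidazole, DMF, 23 °C
Reagents that add atoms: tert-butyl(chloro)dimethylsilane (CC(C)(C)[Si](C)(C)Cl)
Why: Standard silylation of the primary alcohol.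

Step 11
Reactants: 15 1-{[(E)-1,2-dichloroethenyl]oxymethyl}-4-methoxybenzene; 19 (R)-[(6-bromo-4-methylhexyl)oxy](tert-butyl)dimethylsilane
Product: 21 (S)-tert-butyl({8-[(4-methoxybenzyl)oxy]-4-methyloct-7-yn-1-yl}oxy)dimethylsilane, via lithium alkoxyacetylide 20 (not isolated)
Conditions: n-BuLi (2.1 equiv), THF, −78 → −40 °C; then 19, HMPA, −78 → 23 °C
Reagents that add atoms: none
Why: Dehydrochlorination and chlorine–lithium exchange of the dichlorovinyl ether give the lithium alkoxyacetylide, which is alkylated by the primary bromide (SN2); the ynol ether is used without delay because benzyl alkynyl ethers rearrange on heating.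

Step 12
Reactants: 21 (S)-tert-butyl({8-[(4-methoxybenzyl)oxy]-4-methyloct-7-yn-1-yl}oxy)dimethylsilane; 12 2-[(1Z,5R,6Z)-7-iodo-2-methyl-5-[(triisopropylsilyl)ethynyl]octa-1,6-dien-1-yl]-4,4,5,5-tetramethyl-1,3,2-dioxaborolane
Product: 23 open-chain dienyl ether: (E)-PMB enol ether C2=C1 and (Z)-C15=C16; C1 carries the (S)-3-methyl-6-(TBS-oxy)hexyl chain (C14–C9), C16 carries (R)-C7 with the TIPS-ethynyl group and the (Z)-4-(Bpin)-3-methylbut-3-enyl chain, via alkenylzirconocene chloride 22 (not isolated)
Conditions: Cp2Zr(H)Cl, THF, 23 °C; then 12, Pd(PPh3)4 (5 mol%), ZnCl2 (0.6 equiv), THF, 23 → 40 °C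
Reagents that add atoms: none
Why: syn-Hydrozirconation of the alkoxyalkyne puts zirconium on the carbon remote from oxygen (C1) and hydrogen on C2, and palladium-catalysed alkenyl–alkenyl coupling (Negishi protocol with ZnCl2 as shuttle) with retention on both partners gives the (E)-enol ether/(Z)-alkene diene, while the base-free conditions spare the boronate.

Step 13
Reactants: 23 open-chain dienyl ether (TBS ether, TIPS-alkyne)
Product: 24 hydroxy enyne: 23 with free C9 hydroxyl and terminal alkyne C8≡C19H
Conditions: n-Bu4NF, THF, 0 → 23 °C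
Reagents that add atoms: none
Why: Fluoride cleaves the O–Si bond of the primary silyl ether and the C–Si bond of the silylalkyne in one operation, and enol ether and pinacol boronate tolerate these conditions.

Step 14
Reactants: 24 hydroxy enyne
Product: 25 ynal: 24 with C9 as aldehyde
Conditions: Dess–Martin periodinane, pyridine, CH2Cl2, 0 °C
Reagents that add atoms: none
Why: Dess–Martin oxidation of the primary alcohol under buffered, non-acidic conditions that are compatible with the enol ether diene and the terminal alkyne.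

Step 15
Reactants: 25 ynal
Product: 27 macrocyclic allylic alcohol: (7R,9R,12S)-eleven-membered ring (C1, C15, C16, C7–C14) with (E)-PMB-oxymethylidene on C1, (Z)-C15=C16, methylidene on C8, hydroxyl on C9, methyl on C12 and C15 and the (Z)-4-(Bpin)-3-methylbut-3-enyl chain on C7, via macrocyclic triethylsilyl ether 26 (not isolated)
Conditions: Ni(cod)2 (30 mol%), SIPr·HCl, KOt-Bu, Et3SiH, THF (0.005 M, slow addition), 23 °C; then n-Bu4NF, 0 °C
Reagents that add atoms: none
Why: Nickel-catalysed reductive ynal macrocyclisation (oxidative cyclisation of alkyne and aldehyde at zerovalent nickel, then σ-bond metathesis with the silane), in which the bulky carbene ligand directs C–C bond formation to the internal alkyne carbon (exo mode, documented for terminal ynals) and so gives the eleven-membered ring with the 1,1-disubstituted alkene; C9 is expected to form under substrate control from C7 (minimised allylic strain about C8), and any epimer is removed at the alcohol stage.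

Step 16
Reactants: 27 macrocyclic allylic alcohol
Product: 28 macrocyclic acetate: 27 with acetoxy on C9
Conditions: Ac2O, pyridine, DMAP (cat.), CH2Cl2, 0 → 23 °C
Reagents that add atoms: acetic anhydride (CC(=O)OC(C)=O)
Why: Acetylation of the secondary allylic alcohol before the diol is unveiled, so that no selective acylation is needed later.

Step 17
Reactants: 28 macrocyclic acetate
Product: 29 cycloadduct: tricyclic skeleton of the target (cis-fused hydrindene bridged by the eleven-membered ring) with Bpin on C3 (cis to C5), PMB-oxy on C2 (trans to boron) and acetoxy on C9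
Conditions: PhMe (0.01 M), BHT, sealed tube, 160 °C
Reagents that add atoms: none
Why: A thermal intramolecular [4+2] cycloaddition (type 1, 1,6,8-nonatriene pattern) joins the 1-alkoxydiene C2=C1–C15=C16 to the (Z)-alkenylboronate C3=C4; the closest known reactions are intramolecular Diels–Alder reactions of (Z)-dienes and of alkenylboronate dienophiles. The cyclopentane (C4–C5–C6–C7–C16) closes by the C16–C4 bond through the three-carbon tether on the Z terminus of the diene, and the cyclohexene (C1–C2–C3–C4–C16–C15) closes in the same concerted event by the C2–C3 bond, leaving the tetrasubstituted C1=C15 alkene. Because the tether sits on the inside of the diene, only the transition state with the tether exo and the C4 methyl endo is reachable, which makes the ring fusion cis (H-16 and the C4 methyl on one face). Suprafacial addition then carries the alkene geometries into the ring: boron, cis to the tether on the dienophile, ends on C3 cis to C5, and the outside oxygen of the (E)-enol ether ends on C2 cis to H-16 and trans to boron. The diene face is chosen by C7: allylic 1,3-strain against C1 and the C2–H holds H-7 in the diene plane, with the macrocyclic arm C8 on one face and the tether C6 on the other, so H-16 forms trans to H-7. The selectivity needed is cycloaddition over the suprafacial [1,5]-hydrogen shift of H-7 to C2, and it is favoured by the alkoxy-raised diene HOMO, the boron-lowered dienophile LUMO and the 2,3-disubstitution of the diene, which favours the cisoid conformer.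

Step 18
Reactants: 29 cycloadduct
Product: 30 3-hydroxy-2-PMB ether: 29 with hydroxyl in place of Bpin on C3
Conditions: NaBO3·4H2O, THF/H2O (1:1), 23 °C
Reagents that add atoms: sodium perborate ([Na+].[Na+].O[B-]1(O)OO[B-](O)(O)OO1)
Why: Perborate oxidation of the secondary alkylboronate proceeds by 1,2-migration of carbon from boron to oxygen with retention at C3, and the mild basicity spares the acetate.

Step 19
Reactants: 30 3-hydroxy-2-PMB ether
Product: 31 target CNP0192310.2 (9-acetoxy-2,3-diol)
Conditions: DDQ, CH2Cl2/pH 7 buffer (10:1), 0 °C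
Reagents that add atoms: none
Why: Oxidative cleavage of the 4-methoxybenzyl ether by DDQ (benzylic hydride abstraction, hydrolysis of the oxocarbenium ion) in wet solvent frees the C2 hydroxyl without touching acetate or alkenes, and water suppresses acetal formation with the neighbouring hydroxyl.

**Compound list**

1 | (E)-4,4-dimethoxybut-2-enal | COC(OC)/C=C/C=O | starting material
2 | ethynyltri(propan-2-yl)silane | C#C[Si](C(C)C)(C(C)C)C(C)C | starting material
3 | (S)-4,4-dimethoxy-3-[(triisopropylsilyl)ethynyl]butanal | COC(OC)[C@H](C#C[Si](C(C)C)(C(C)C)C(C)C)CC=O | intermediate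
4 | (S)-4,4-dimethoxy-3-[(triisopropylsilyl)ethynyl]butan-1-ol | COC(OC)[C@H](C#C[Si](C(C)C)(C(C)C)C(C)C)CCO | intermediate
5 | (S)-[3-(dimethoxymethyl)-5-iodopent-1-yn-1-yl]tri(propan-2-yl)silane | COC(OC)[C@H](C#C[Si](C(C)C)(C(C)C)C(C)C)CCI | intermediate
6 | propyne | CC#C | starting material
7 | dibromo[(Z)-2-bromoprop-1-en-1-yl]borane | C/C(Br)=C/B(Br)Br | intermediate (not isolated)
8 | 2-[(Z)-2-bromoprop-1-en-1-yl]-4,4,5,5-tetramethyl-1,3,2-dioxaborolane | C/C(Br)=C/B1OC(C)(C)C(C)(C)O1 | intermediate
9 | [(3S)-3-(dimethoxymethyl)-5-(triisopropylsilyl)pent-4-yn-1-yl]zinc iodide | COC(OC)[C@H](C#C[Si](C(C)C)(C(C)C)C(C)C)CC[Zn]I | intermediate (not isolated)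
10 | 2-[(1Z,5S)-5-(dimethoxymethyl)-2-methyl-7-(triisopropylsilyl)hept-1-en-6-yn-1-yl]-4,4,5,5-tetramethyl-1,3,2-dioxaborolane | COC(OC)[C@H](C#C[Si](C(C)C)(C(C)C)C(C)C)CC/C(C)=C\B1OC(C)(C)C(C)(C)O1 | intermediate
11 | (2S,5Z)-5-methyl-6-(Bpin)-2-[(triisopropylsilyl)ethynyl]hex-5-enal | O=C[C@H](C#C[Si](C(C)C)(C(C)C)C(C)C)CC/C(C)=C\B1OC(C)(C)C(C)(C)O1 | intermediate
12 | 2-[(1Z,5R,6Z)-7-iodo-2-methyl-5-[(triisopropylsilyl)ethynyl]octa-1,6-dien-1-yl]-4,4,5,5-tetramethyl-1,3,2-dioxaborolane | C/C(I)=C/[C@H](C#C[Si](C(C)C)(C(C)C)C(C)C)CC/C(C)=C\B1OC(C)(C)C(C)(C)O1 | intermediate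
13 | (4-methoxyphenyl)methanol | COc1ccc(CO)cc1 | starting material
14 | trichloroethene | ClC=C(Cl)Cl | starting material
15 | 1-{[(E)-1,2-dichloroethenyl]oxymethyl}-4-methoxybenzene | COc1ccc(CO/C(Cl)=C\Cl)cc1 | intermediate
16 | (R)-citronellyl bromide, (R)-8-bromo-2,6-dimethyloct-2-ene | CC(C)=CCC[C@@H](C)CCBr | starting material
17 | (R)-6-bromo-4-methylhexanal | O=CCC[C@@H](C)CCBr | intermediate (not isolated)
18 | (R)-6-bromo-4-methylhexan-1-ol | OCCC[C@@H](C)CCBr | intermediate
19 | (R)-[(6-bromo-4-methylhexyl)oxy](tert-butyl)dimethylsilane | CC(C)(C)[Si](C)(C)OCCC[C@@H](C)CCBr | intermediate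
20 | lithium [(4-methoxybenzyl)oxy]acetylide | [Li]C#COCc1ccc(OC)cc1 | intermediate (not isolated)
21 | (S)-tert-butyl({8-[(4-methoxybenzyl)oxy]-4-methyloct-7-yn-1-yl}oxy)dimethylsilane | COc1ccc(COC#CCC[C@H](C)CCCO[Si](C)(C)C(C)(C)C)cc1 | intermediate
22 | (E,R)-chloro{1-[(4-methoxybenzyl)oxy]-5-methyl-8-(TBS-oxy)oct-1-en-2-yl}bis(cyclopentadienyl)zirconium, zirconium on C1 cis to the C2 hydrogen (cyclopentadienyl rings drawn σ-bonded) | COc1ccc(CO/C=C(\CC[C@H](C)CCCO[Si](C)(C)C(C)(C)C)[Zr](Cl)(C2C=CC=C2)C2C=CC=C2)cc1 | intermediate (not isolated)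
23 | open-chain dienyl ether: (E)-PMB enol ether C2=C1, (Z)-C15=C16, (S)-C12 chain with TBS-oxy on C9, (R)-C7 with TIPS-ethynyl and (Z)-alkenyl-Bpin chain | COc1ccc(CO/C=C(\CC[C@H](C)CCCO[Si](C)(C)C(C)(C)C)/C(C)=C\[C@H](C#C[Si](C(C)C)(C(C)C)C(C)C)CC/C(C)=C\B2OC(C)(C)C(C)(C)O2)cc1 | intermediate
24 | hydroxy enyne: 23 with free C9 hydroxyl and terminal alkyne | COc1ccc(CO/C=C(\CC[C@H](C)CCCO)/C(C)=C\[C@H](C#C)CC/C(C)=C\B2OC(C)(C)C(C)(C)O2)cc1 | intermediate
25 | ynal: 24 with C9 aldehyde | COc1ccc(CO/C=C(\CC[C@H](C)CCC=O)/C(C)=C\[C@H](C#C)CC/C(C)=C\B2OC(C)(C)C(C)(C)O2)cc1 | intermediate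
26 | (7R,9R,12S)-macrocyclic triethylsilyl ether: eleven-membered ring with (E)-PMB-oxymethylidene on C1, (Z)-C15=C16, methylidene on C8, triethylsilyloxy on C9 | C=C1[C@H](O[Si](CC)(CC)CC)CC[C@@H](C)CC/C(=C\OCc2ccc(OC)cc2)/C(C)=C\[C@H]1CC/C(C)=C\B3OC(C)(C)C(C)(C)O3 | intermediate (not isolated)
27 | (7R,9R,12S)-macrocyclic allylic alcohol: 26 with free C9 hydroxyl | C=C1[C@H](O)CC[C@@H](C)CC/C(=C\OCc2ccc(OC)cc2)/C(C)=C\[C@H]1CC/C(C)=C\B3OC(C)(C)C(C)(C)O3 | intermediate
28 | (7R,9R,12S)-macrocyclic acetate, cycloaddition precursor | C=C1[C@H](OC(C)=O)CC[C@@H](C)CC/C(=C\OCc2ccc(OC)cc2)/C(C)=C\[C@H]1CC/C(C)=C\B3OC(C)(C)C(C)(C)O3 | intermediate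
29 | (2S,3R,4S,7R,9R,12S,16S)-cycloadduct: target skeleton with Bpin on C3, PMB-oxy on C2, acetoxy on C9 | C=C1[C@H](OC(C)=O)CC[C@@H](C)CCC2=C(C)[C@H]3[C@H]1CC[C@@]3(C)[C@@H](B4OC(C)(C)C(C)(C)O4)[C@@H]2OCc5ccc(OC)cc5 | intermediate
30 | (2R,3R,4R,7R,9R,12S,16R)-3-hydroxy-2-PMB ether | C=C1[C@H](OC(C)=O)CC[C@@H](C)CCC2=C(C)[C@H]3[C@H]1CC[C@@]3(C)[C@@H](O)[C@@H]2OCc5ccc(OC)cc5 | intermediate
31 | CNP0192310.2, (2R,3R,4R,7R,9R,12S,16R)-9-acetoxy-2,3-diol | C=C1[C@H](OC(C)=O)CC[C@@H](C)CCC2=C(C)[C@H]3[C@H]1CC[C@@]3(C)[C@@H](O)[C@@H]2O | target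

**Step count and risks**

Total step count: 19. Longest linear sequence: 14 steps (1–3, 5–7, 12–19).

The three steps most likely to fail:

Step 17. The twisted Z-diene may cyclise slowly, so that the suprafacial [1,5]-hydrogen migration from C7 to C2 outruns ring closure at the temperature needed. The fallback moves the cyclisation from the thermal pericyclic pathway to a metal template. It sets out from 28, which is treated with [Rh(cod)Cl]2 and tris(1,1,1,3,3,3-hexafluoropropan-2-yl) phosphite in THF at 40–55 °C. Diene and alkene then couple by oxidative cyclisation and reductive elimination at rhodium, a known intramolecular [4+2] mode for unactivated diene–ene pairs. The Z-diene again allows only the cis-fused adduct, and the route is re-entered at 29. This fallback makes no further compound, so its entry below is F0.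

Step 15. Induction from C7 to the new carbinol carbon C9 during ring closure may be poor, and the exo regioselectivity may erode. The fallback replaces substrate control by reagent control. It sets out from alcohol 27 as its C9 epimer mixture. Dess–Martin oxidation should give the macrocyclic α-methylene ketone F1. Reduction of ketone F1 with (S)-2-methyl-CBS-oxazaborolidine and catecholborane (alkenyl as the large group) should return (9R)-27, where the route is re-entered.

Step 7. Aldehyde 11 may epimerise or isomerise to the allene at C7 under the basic ylide, and the Z-selectivity may be incomplete. The fallback avoids the ylide. It sets out from 11. Dibromo-olefination under non-basic conditions (CBr4, PPh3, Zn, CH2Cl2, 0 °C) should give the 1,1-dibromoalkene F2. Palladium-catalysed trans-selective monomethylation of dibromide F2 (MeZnCl, PdCl2(DPEphos), THF) should replace the bromine trans to C7 and give the (Z)-2-bromoalkene F3. Bromide F3 takes the place of iodide 12 in the coupling of step 12 (Pd(P(t-Bu)3)2 for the hindered bromide), and the route is re-entered at 23.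

**Further compounds**

F0 | step 17 | none | none
F1 | step 15 | (7R,12S)-macrocyclic α-methylene ketone, C9 ketone of 27 | C=C1C(=O)CC[C@@H](C)CC/C(=C\OCc2ccc(OC)cc2)/C(C)=C\[C@H]1CC/C(C)=C\B3OC(C)(C)C(C)(C)O3
F2 | step 7 | 2-[(1Z,5R)-7,7-dibromo-2-methyl-5-[(triisopropylsilyl)ethynyl]hepta-1,6-dien-1-yl]-4,4,5,5-tetramethyl-1,3,2-dioxaborolane | BrC(Br)=C[C@H](C#C[Si](C(C)C)(C(C)C)C(C)C)CC/C(C)=C\B1OC(C)(C)C(C)(C)O1
F3 | step 7 | 2-[(1Z,5R,6Z)-7-bromo-2-methyl-5-[(triisopropylsilyl)ethynyl]octa-1,6-dien-1-yl]-4,4,5,5-tetramethyl-1,3,2-dioxaborolane | C/C(Br)=C/[C@H](C#C[Si](C(C)C)(C(C)C)C(C)C)CC/C(C)=C\B1OC(C)(C)C(C)(C)O1
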